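**Retrosynthetic overview**
1. Target 25 ⇐ MOM-protected aryl-decalin 19 by late arene work: ortho-lithiation/formylation between two MOM ethers, MOM removal, temporary catechol silylene, O-sulfation of the remaining phenol, fluoride desilylation.
2. Ring A is formed last: 19 ⇐ triene 17 by ring-closing metathesis (C2=C3) and diimide reduction.
3. The C10–C1 bond and the C5=C6 alkene ⇐ Johnson–Claisen rearrangement of ring-B allylic alcohol 13; 13 ⇐ ketone 9 by 1,3-oxygen transposition (enol triflate, reduction, SeO2).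
4. Key disconnection, C9–C11: intermolecular aldol condensation of ring-B ketone 5 with aryl aldehyde 2, then reductive methylation to set the C9 quaternary centre.
5. Ring B is bought: 5 ⇐ (R)-(+)-pulegone 3 (C8 stereocentre, gem-dimethyl carbon C4) + vinylmagnesium bromide; 2 ⇐ 2,4,5-trihydroxybenzaldehyde 1.

Assumption: the aryl hydrogen sulfate is prepared and handled as its sodium salt; the given SMILES is its protonated form.

Atom labels: decalin carbons C1–C10 (C4 = CMe2, C5=C6 alkene, C8 = CHMe, C9 = quaternary carbon, C10 = ring-fusion CH), C11 = benzylic CH2; arene carbons C1'–C6' (C1' carries C11, C2' the sulfate, C3' the formyl group). MOM = methoxymethyl. The target has the C8 and C9 methyls trans, and C1 cis to the C9 methyl.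

**Step 1**
Reactants: 1 2,4,5-trihydroxybenzaldehyde
Product: 2 2,4,5-tris(methoxymethoxy)benzaldehyde
Conditions: NaH (3.3 equiv), MOMCl (3.5 equiv), DMF, 0 °C to rt
Reagents that add atoms: chloromethyl methyl ether COCCl
Why: Williamson-type O-alkylation of the three phenoxides gives acetal ethers that survive base, Li/NH3 and organolithiums and later direct the ortho-lithiation; no stereocentre is formed.

**Step 2**
Reactants: 3 (R)-(+)-pulegone
Product: 5 (2S,5R)-5-methyl-2-(2-methylbut-3-en-2-yl)cyclohexan-1-one, via bromomagnesium enolate 4 (not isolated)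
Conditions: CH2=CHMgBr (1.5 equiv), CuBr·SMe2 (10 mol %), THF, −30 to 0 °C; then aq. NH4Cl
Reagents that add atoms: vinylmagnesium bromide C=C[Mg]Br
Why: copper-catalysed conjugate (1,4-) addition of the vinyl Grignard reagent to the s-cis exocyclic enone builds the quaternary gem-dimethyl carbon C4; the C8 methyl centre comes unchanged from pulegone, and the epimerisable C5 centre (trans major, used as the mixture) is later made planar.

**Step 3**
Reactants: 5 (2S,5R)-5-methyl-2-(2-methylbut-3-en-2-yl)cyclohexan-1-one; 2 2,4,5-tris(methoxymethoxy)benzaldehyde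
Product: 7 (2E,3R,6R)-3-methyl-6-(2-methylbut-3-en-2-yl)-2-{[2,4,5-tris(methoxymethoxy)phenyl]methylidene}cyclohexan-1-one, via aldol adduct 6 (not isolated)
Conditions: KOH (1.5 equiv), EtOH, 60 °C
Reagents that add atoms: none
Why: intermolecular aldol (Claisen–Schmidt) condensation, in which the enolate of the only α-methylene (C9) adds to the non-enolisable aldehyde and E1cB dehydration gives the E-enone; allylic 1,3-strain makes the C8 methyl axial and base equilibration puts the C5 substituent equatorial, cis to that methyl.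

**Step 4**
Reactants: 7 (2E,3R,6R)-3-methyl-6-(2-methylbut-3-en-2-yl)-2-{[2,4,5-tris(methoxymethoxy)phenyl]methylidene}cyclohexan-1-one
Product: 9 (2R,3R,6R)-2,3-dimethyl-6-(2-methylbut-3-en-2-yl)-2-{[2,4,5-tris(methoxymethoxy)phenyl]methyl}cyclohexan-1-one, via lithium enolate 8 (not isolated)
Conditions: Li (2.3 equiv), NH3(l)/THF, −78 °C; then MeI (5 equiv), −78 to −33 °C; NH4Cl
Reagents that add atoms: iodomethane CI
Why: dissolving-metal reduction of the aryl-conjugated enone gives the C9=C10 enolate regiospecifically, and this reductive alkylation with MeI occurs anti to the pseudoaxial C8 methyl (allylic 1,2-strain), so the new C9 methyl is trans to the C8 methyl (2R).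

**Step 5**
Reactants: 9 (2R,3R,6R)-2,3-dimethyl-6-(2-methylbut-3-en-2-yl)-2-{[2,4,5-tris(methoxymethoxy)phenyl]methyl}cyclohexan-1-one
Product: 11 (5R,6R)-5,6-dimethyl-2-(2-methylbut-3-en-2-yl)-6-{[2,4,5-tris(methoxymethoxy)phenyl]methyl}cyclohex-1-en-1-yl trifluoromethanesulfonate, via potassium enolate 10 (not isolated)
Conditions: KN(SiMe3)2 (1.3 equiv), THF, −78 to 0 °C; PhNTf2 (1.4 equiv), −78 °C to rt
Reagents that add atoms: N-phenylbis(trifluoromethanesulfonimide) O=S(=O)(N(c1ccccc1)S(=O)(=O)C(F)(F)F)C(F)(F)F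
Why: the ketone can enolise only towards C5 because C9 is quaternary, so enolate O-triflation gives a single enol triflate and removes the C5 stereocentre.

**Step 6**
Reactants: 11 (5R,6R)-5,6-dimethyl-2-(2-methylbut-3-en-2-yl)-6-{[2,4,5-tris(methoxymethoxy)phenyl]methyl}cyclohex-1-en-1-yl trifluoromethanesulfonate
Product: 12 1-{[(1R,6R)-1,6-dimethyl-3-(2-methylbut-3-en-2-yl)cyclohex-2-en-1-yl]methyl}-2,4,5-tris(methoxymethoxy)benzene
Conditions: Pd(OAc)2 (5 mol %), PPh3 (10 mol %), HCO2H (2 equiv), n-Bu3N (3 equiv), DMF, 60 °C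
Reagents that add atoms: none
Why: palladium-catalysed formate reduction of the vinyl triflate (oxidative addition to zerovalent palladium, formate decarboxylation, C–H reductive elimination) replaces OTf by H and leaves the C10=C5 alkene.

**Step 7**
Reactants: 12 1-{[(1R,6R)-1,6-dimethyl-3-(2-methylbut-3-en-2-yl)cyclohex-2-en-1-yl]methyl}-2,4,5-tris(methoxymethoxy)benzene
Product: 13 (1R,4R,5R)-4,5-dimethyl-2-(2-methylbut-3-en-2-yl)-4-{[2,4,5-tris(methoxymethoxy)phenyl]methyl}cyclohex-2-en-1-ol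
Conditions: SeO2 (0.5 equiv), t-BuOOH (3 equiv), CH2Cl2, rt
Reagents that add atoms: selenium dioxide O=[Se]=O; tert-butyl hydroperoxide CC(C)(C)OO
Why: SeO2 allylic hydroxylation (ene reaction at C10, then [2,3]-sigmatropic shift) can use only the C6 hydrogens because C4 and C9 are quaternary, and it runs suprafacially on the ring face opposite the C8 methyl and the pseudoaxial benzyl group, placing the C6 hydroxyl trans to the C8 methyl (1R).

**Step 8**
Reactants: 13 (1R,4R,5R)-4,5-dimethyl-2-(2-methylbut-3-en-2-yl)-4-{[2,4,5-tris(methoxymethoxy)phenyl]methyl}cyclohex-2-en-1-ol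
Product: 15 ethyl 2-[(1S,5R,6R)-5,6-dimethyl-2-(2-methylbut-3-en-2-yl)-6-{[2,4,5-tris(methoxymethoxy)phenyl]methyl}cyclohex-2-en-1-yl]acetate, via ketene acetal 14 (not isolated)
Conditions: CH3C(OEt)3 (10 equiv), EtCO2H (10 mol %), 140 °C, EtOH distilled off
Reagents that add atoms: triethyl orthoacetate CCOC(C)(OCC)OCC
Why: the Johnson–Claisen [3,3]-sigmatropic rearrangement forms the C10–C1 bond on the face that carried the C6 oxygen (suprafacial chirality transfer, so C1 is cis to the C9 methyl, 1S) and at the same time moves the alkene to C5=C6.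

**Step 9**
Reactants: 15 ethyl 2-[(1S,5R,6R)-5,6-dimethyl-2-(2-methylbut-3-en-2-yl)-6-{[2,4,5-tris(methoxymethoxy)phenyl]methyl}cyclohex-2-en-1-yl]acetate
Product: 16 2-[(1S,5R,6R)-5,6-dimethyl-2-(2-methylbut-3-en-2-yl)-6-{[2,4,5-tris(methoxymethoxy)phenyl]methyl}cyclohex-2-en-1-yl]acetaldehyde
Conditions: i-Bu2AlH (1.1 equiv), CH2Cl2, −78 °C; aq. potassium sodium tartrate
Reagents that add atoms: none
Why: partial hydride reduction of the ester stops at the aldehyde because the tetrahedral aluminium hemiacetal is stable at −78 °C and collapses only on work-up.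

**Step 10**
Reactants: 16 2-[(1S,5R,6R)-5,6-dimethyl-2-(2-methylbut-3-en-2-yl)-6-{[2,4,5-tris(methoxymethoxy)phenyl]methyl}cyclohex-2-en-1-yl]acetaldehyde
Product: 17 1-{[(1R,2S,6R)-1,6-dimethyl-3-(2-methylbut-3-en-2-yl)-2-(prop-2-en-1-yl)cyclohex-3-en-1-yl]methyl}-2,4,5-tris(methoxymethoxy)benzene
Conditions: Ph3PCH3Br (2 equiv), KOt-Bu (1.9 equiv), THF, 0 °C to rt
Reagents that add atoms: methyltriphenylphosphonium bromide C[P+](c1ccccc1)(c1ccccc1)c1ccccc1.[Br-]
Why: Wittig methylenation of the unhindered aldehyde gives the C10 allyl group without touching any stereocentre.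

**Step 11**
Reactants: 17 1-{[(1R,2S,6R)-1,6-dimethyl-3-(2-methylbut-3-en-2-yl)-2-(prop-2-en-1-yl)cyclohex-3-en-1-yl]methyl}-2,4,5-tris(methoxymethoxy)benzene
Product: 18 1-{[(1R,2R,8aS)-1,2,5,5-tetramethyl-1,2,3,5,8,8a-hexahydronaphthalen-1-yl]methyl}-2,4,5-tris(methoxymethoxy)benzene
Conditions: second-generation Grubbs catalyst RuCl2(=CHPh)(H2IMes)(PCy3) (5 mol %), CH2Cl2 (5 mM), 40 °C
Reagents that add atoms: none
Why: ring-closing metathesis of the two terminal alkenes closes ring A as a cyclohexene with loss of ethene, the hindered trisubstituted C5=C6 alkene being inert to the catalyst.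

**Step 12**
Reactants: 18 1-{[(1R,2R,8aS)-1,2,5,5-tetramethyl-1,2,3,5,8,8a-hexahydronaphthalen-1-yl]methyl}-2,4,5-tris(methoxymethoxy)benzene
Product: 19 1-{[(1R,2R,8aS)-1,2,5,5-tetramethyl-1,2,3,5,6,7,8,8a-octahydronaphthalen-1-yl]methyl}-2,4,5-tris(methoxymethoxy)benzene
Conditions: TsNHNH2 (10 equiv), NaOAc (12 equiv), DME/H2O, 85 °C
Reagents that add atoms: none
Why: diimide reduction (concerted syn transfer of H2) saturates the cis-disubstituted C2=C3 alkene far faster than the hindered trisubstituted C5=C6 alkene and leaves arene and acetals alone.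

**Step 13**
Reactants: 19 1-{[(1R,2R,8aS)-1,2,5,5-tetramethyl-1,2,3,5,6,7,8,8a-octahydronaphthalen-1-yl]methyl}-2,4,5-tris(methoxymethoxy)benzene
Product: 21 2,3,6-tris(methoxymethoxy)-5-{[(1R,2R,8aS)-1,2,5,5-tetramethyl-1,2,3,5,6,7,8,8a-octahydronaphthalen-1-yl]methyl}benzaldehyde, via aryllithium 20 (not isolated)
Conditions: n-BuLi (1.5 equiv), TMEDA (1.5 equiv), THF, −78 to 0 °C; DMF (3 equiv), −78 °C to rt; aq. NH4Cl
Reagents that add atoms: N,N-dimethylformamide CN(C)C=O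
Why: directed ortho-metalation takes place at the only ring position flanked by two MOM ethers (C3'), and the aryllithium is formylated by DMF.

**Step 14**
Reactants: 21 2,3,6-tris(methoxymethoxy)-5-{[(1R,2R,8aS)-1,2,5,5-tetramethyl-1,2,3,5,6,7,8,8a-octahydronaphthalen-1-yl]methyl}benzaldehyde
Product: 22 2,3,6-trihydroxy-5-{[(1R,2R,8aS)-1,2,5,5-tetramethyl-1,2,3,5,6,7,8,8a-octahydronaphthalen-1-yl]methyl}benzaldehyde
Conditions: HCl (1.25 M in MeOH), THF, 0 °C to rt, argon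
Reagents that add atoms: none
Why: acid-catalysed acetal exchange with methanol removes the three MOM groups under conditions too mild to protonate the trisubstituted alkene.

**Step 15**
Reactants: 22 2,3,6-trihydroxy-5-{[(1R,2R,8aS)-1,2,5,5-tetramethyl-1,2,3,5,6,7,8,8a-octahydronaphthalen-1-yl]methyl}benzaldehyde
Product: 23 2,2-di-tert-butyl-5-hydroxy-6-{[(1R,2R,8aS)-1,2,5,5-tetramethyl-1,2,3,5,6,7,8,8a-octahydronaphthalen-1-yl]methyl}-1,3,2-benzodioxasilole-4-carbaldehyde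
Conditions: t-Bu2Si(OTf)2 (1.05 equiv), 2,6-lutidine (2.5 equiv), CH2Cl2, −40 to 0 °C
Reagents that add atoms: di-tert-butylsilyl bis(trifluoromethanesulfonate) CC(C)(C)[Si](OS(=O)(=O)C(F)(F)F)(OS(=O)(=O)C(F)(F)F)C(C)(C)C
Why: the bis-electrophilic silane bridges only the vicinal catechol hydroxyls as a five-membered cyclic silylene, which leaves the isolated C2' phenol free.

**Step 16**
Reactants: 23 2,2-di-tert-butyl-5-hydroxy-6-{[(1R,2R,8aS)-1,2,5,5-tetramethyl-1,2,3,5,6,7,8,8a-octahydronaphthalen-1-yl]methyl}-1,3,2-benzodioxasilole-4-carbaldehyde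
Product: 24 2,2-di-tert-butyl-4-formyl-6-{[(1R,2R,8aS)-1,2,5,5-tetramethyl-1,2,3,5,6,7,8,8a-octahydronaphthalen-1-yl]methyl}-1,3,2-benzodioxasilol-5-yl hydrogen sulfate
Conditions: SO3·pyridine (5 equiv), pyridine, 50 °C
Reagents that add atoms: sulfur trioxide pyridine complex [O-]S(=O)(=O)[n+]1ccccc1
Why: O-sulfonation of the only free phenol by the SO3–amine complex gives the aryl sulfate monoester, isolated as its pyridinium salt.

**Step 17**
Reactants: 24 2,2-di-tert-butyl-4-formyl-6-{[(1R,2R,8aS)-1,2,5,5-tetramethyl-1,2,3,5,6,7,8,8a-octahydronaphthalen-1-yl]methyl}-1,3,2-benzodioxasilol-5-yl hydrogen sulfate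
Product: 25 2-formyl-3,4-dihydroxy-6-{[(1R,2R,8aS)-1,2,5,5-tetramethyl-1,2,3,5,6,7,8,8a-octahydronaphthalen-1-yl]methyl}phenyl hydrogen sulfate
Conditions: HF·pyridine, pyridine/THF, 0 °C; NaHCO3 work-up, reversed-phase chromatography
Reagents that add atoms: none
Why: fluoride-mediated Si–O cleavage removes the silylene under non-acidic conditions that leave the aryl sulfate, the aldehyde and the alkene intact.

**Compound list**
1 | 2,4,5-trihydroxybenzaldehyde | O=Cc1cc(O)c(O)cc1O | starting material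
2 | 2,4,5-tris(methoxymethoxy)benzaldehyde | O=Cc1cc(OCOC)c(OCOC)cc1OCOC | intermediate
3 | (R)-(+)-pulegone, (5R)-5-methyl-2-(propan-2-ylidene)cyclohexan-1-one | C[C@@H]1CCC(=C(C)C)C(=O)C1 | starting material
4 | bromomagnesium (5R)-5-methyl-2-(2-methylbut-3-en-2-yl)cyclohex-1-en-1-olate | C[C@@H]1CCC(C(C)(C)C=C)=C(O[Mg]Br)C1 | intermediate
5 | (2S,5R)-5-methyl-2-(2-methylbut-3-en-2-yl)cyclohexan-1-one (major epimer; the 2R epimer is carried along) | C[C@@H]1CC[C@@H](C(C)(C)C=C)C(=O)C1 | intermediate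
6 | (3R)-2-{hydroxy[2,4,5-tris(methoxymethoxy)phenyl]methyl}-3-methyl-6-(2-methylbut-3-en-2-yl)cyclohexan-1-one (mixture at the other centres) | C[C@@H]1CCC(C(C)(C)C=C)C(=O)C1C(O)c1cc(OCOC)c(OCOC)cc1OCOC | intermediate
7 | (2E,3R,6R)-3-methyl-6-(2-methylbut-3-en-2-yl)-2-{[2,4,5-tris(methoxymethoxy)phenyl]methylidene}cyclohexan-1-one | C[C@@H]1CC[C@H](C(C)(C)C=C)C(=O)/C1=C/c1cc(OCOC)c(OCOC)cc1OCOC | intermediate
8 | lithium (3R,6R)-3-methyl-6-(2-methylbut-3-en-2-yl)-2-{[2,4,5-tris(methoxymethoxy)phenyl]methyl}cyclohex-1-en-1-olate | C[C@@H]1CC[C@H](C(C)(C)C=C)C(O[Li])=C1Cc1cc(OCOC)c(OCOC)cc1OCOC | intermediate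
9 | (2R,3R,6R)-2,3-dimethyl-6-(2-methylbut-3-en-2-yl)-2-{[2,4,5-tris(methoxymethoxy)phenyl]methyl}cyclohexan-1-one | C[C@@H]1CC[C@H](C(C)(C)C=C)C(=O)[C@]1(C)Cc1cc(OCOC)c(OCOC)cc1OCOC | intermediate
10 | potassium (5R,6R)-5,6-dimethyl-2-(2-methylbut-3-en-2-yl)-6-{[2,4,5-tris(methoxymethoxy)phenyl]methyl}cyclohex-1-en-1-olate | C[C@@H]1CCC(C(C)(C)C=C)=C(O[K])[C@]1(C)Cc1cc(OCOC)c(OCOC)cc1OCOC | intermediate
11 | (5R,6R)-5,6-dimethyl-2-(2-methylbut-3-en-2-yl)-6-{[2,4,5-tris(methoxymethoxy)phenyl]methyl}cyclohex-1-en-1-yl trifluoromethanesulfonate | C[C@@H]1CCC(C(C)(C)C=C)=C(OS(=O)(=O)C(F)(F)F)[C@]1(C)Cc1cc(OCOC)c(OCOC)cc1OCOC | intermediate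
12 | 1-{[(1R,6R)-1,6-dimethyl-3-(2-methylbut-3-en-2-yl)cyclohex-2-en-1-yl]methyl}-2,4,5-tris(methoxymethoxy)benzene | C[C@@H]1CCC(C(C)(C)C=C)=C[C@]1(C)Cc1cc(OCOC)c(OCOC)cc1OCOC | intermediate
13 | (1R,4R,5R)-4,5-dimethyl-2-(2-methylbut-3-en-2-yl)-4-{[2,4,5-tris(methoxymethoxy)phenyl]methyl}cyclohex-2-en-1-ol | C[C@@H]1C[C@@H](O)C(C(C)(C)C=C)=C[C@]1(C)Cc1cc(OCOC)c(OCOC)cc1OCOC | intermediate
14 | O-(1-ethoxyethenyl) ether of alcohol 13 (mixed ketene acetal) | C[C@@H]1C[C@@H](OC(=C)OCC)C(C(C)(C)C=C)=C[C@]1(C)Cc1cc(OCOC)c(OCOC)cc1OCOC | intermediate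
15 | ethyl 2-[(1S,5R,6R)-5,6-dimethyl-2-(2-methylbut-3-en-2-yl)-6-{[2,4,5-tris(methoxymethoxy)phenyl]methyl}cyclohex-2-en-1-yl]acetate | C[C@@H]1CC=C(C(C)(C)C=C)[C@@H](CC(=O)OCC)[C@]1(C)Cc1cc(OCOC)c(OCOC)cc1OCOC | intermediate
16 | 2-[(1S,5R,6R)-5,6-dimethyl-2-(2-methylbut-3-en-2-yl)-6-{[2,4,5-tris(methoxymethoxy)phenyl]methyl}cyclohex-2-en-1-yl]acetaldehyde | C[C@@H]1CC=C(C(C)(C)C=C)[C@@H](CC=O)[C@]1(C)Cc1cc(OCOC)c(OCOC)cc1OCOC | intermediate
17 | 1-{[(1R,2S,6R)-1,6-dimethyl-3-(2-methylbut-3-en-2-yl)-2-(prop-2-en-1-yl)cyclohex-3-en-1-yl]methyl}-2,4,5-tris(methoxymethoxy)benzene | C[C@@H]1CC=C(C(C)(C)C=C)[C@@H](CC=C)[C@]1(C)Cc1cc(OCOC)c(OCOC)cc1OCOC | intermediate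
18 | 1-{[(1R,2R,8aS)-1,2,5,5-tetramethyl-1,2,3,5,8,8a-hexahydronaphthalen-1-yl]methyl}-2,4,5-tris(methoxymethoxy)benzene | C[C@@H]1CC=C2[C@@H](CC=CC2(C)C)[C@]1(C)Cc1cc(OCOC)c(OCOC)cc1OCOC | intermediate
19 | 1-{[(1R,2R,8aS)-1,2,5,5-tetramethyl-1,2,3,5,6,7,8,8a-octahydronaphthalen-1-yl]methyl}-2,4,5-tris(methoxymethoxy)benzene | C[C@@H]1CC=C2[C@@H](CCCC2(C)C)[C@]1(C)Cc1cc(OCOC)c(OCOC)cc1OCOC | intermediate
20 | [2,3,6-tris(methoxymethoxy)-5-{[(1R,2R,8aS)-1,2,5,5-tetramethyl-1,2,3,5,6,7,8,8a-octahydronaphthalen-1-yl]methyl}phenyl]lithium | C[C@@H]1CC=C2[C@@H](CCCC2(C)C)[C@]1(C)Cc1cc(OCOC)c(OCOC)c([Li])c1OCOC | intermediate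
21 | 2,3,6-tris(methoxymethoxy)-5-{[(1R,2R,8aS)-1,2,5,5-tetramethyl-1,2,3,5,6,7,8,8a-octahydronaphthalen-1-yl]methyl}benzaldehyde | C[C@@H]1CC=C2[C@@H](CCCC2(C)C)[C@]1(C)Cc1cc(OCOC)c(OCOC)c(C=O)c1OCOC | intermediate
22 | 2,3,6-trihydroxy-5-{[(1R,2R,8aS)-1,2,5,5-tetramethyl-1,2,3,5,6,7,8,8a-octahydronaphthalen-1-yl]methyl}benzaldehyde | C[C@@H]1CC=C2[C@@H](CCCC2(C)C)[C@]1(C)Cc1cc(O)c(O)c(C=O)c1O | intermediate
23 | 2,2-di-tert-butyl-5-hydroxy-6-{[(1R,2R,8aS)-1,2,5,5-tetramethyl-1,2,3,5,6,7,8,8a-octahydronaphthalen-1-yl]methyl}-1,3,2-benzodioxasilole-4-carbaldehyde | C[C@@H]1CC=C2[C@@H](CCCC2(C)C)[C@]1(C)Cc1cc2O[Si](C(C)(C)C)(C(C)(C)C)Oc2c(C=O)c1O | intermediate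
24 | 2,2-di-tert-butyl-4-formyl-6-{[(1R,2R,8aS)-1,2,5,5-tetramethyl-1,2,3,5,6,7,8,8a-octahydronaphthalen-1-yl]methyl}-1,3,2-benzodioxasilol-5-yl hydrogen sulfate | C[C@@H]1CC=C2[C@@H](CCCC2(C)C)[C@]1(C)Cc1cc2O[Si](C(C)(C)C)(C(C)(C)C)Oc2c(C=O)c1OS(=O)(=O)O | intermediate
25 | 2-formyl-3,4-dihydroxy-6-{[(1R,2R,8aS)-1,2,5,5-tetramethyl-1,2,3,5,6,7,8,8a-octahydronaphthalen-1-yl]methyl}phenyl hydrogen sulfate | C[C@@H]1CC=C2[C@@H](CCCC2(C)C)[C@]1(C)Cc1cc(O)c(O)c(C=O)c1OS(=O)(=O)O | target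

**Step count**
Total: 17 steps. Longest linear sequence: 16 steps (3 → 25 through steps 2–17; equally 1 → 25 through steps 1 and 3–17).

**Steps most likely to fail, with fallbacks**

Step 5. The ketone of 9 lies between a quaternary carbon and a methine that carries a tertiary alkyl group, so enolate formation and O-triflation may stall. The fallback sets out from 9 and changes the transposition tactic. Soft enolisation with Me3SiOTf/Et3N (CH2Cl2, 0 °C to rt) gives the trimethylsilyl enol ether F1. Saegusa–Ito dehydrogenation with Pd(OAc)2 (divalent palladium, 1 equiv, MeCN, 40 °C) gives the cyclohex-2-enone F2. Nucleophilic epoxidation (30% H2O2, NaOH, MeOH, 0 °C) occurs trans to the C8 methyl and gives the epoxy ketone F3. Wharton transposition (N2H4·H2O, AcOH, MeOH, rt) turns F3 into allylic alcohol 13, where the route is rejoined; 11 and 12 are bypassed.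

Step 7. The alkene of 12 is flanked by two quaternary carbons, so the SeO2 ene step may be slow, may over-oxidise, or may give the wrong face. The fallback sets out from 12. Allylic oxidation with CrO3·3,5-dimethylpyrazole (CH2Cl2, −20 °C) gives the transposed cyclohexenone F4. Corey–Bakshi–Shibata reduction of F4 with the (S)-configured B-methyl oxazaborolidine derived from diphenylprolinol and catecholborane (toluene, −78 °C) sets the carbinol by reagent control and comes back to the route at 13.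

Step 16. The phenol of 23 is hindered, hydrogen-bonded to the aldehyde, and the product is a salt that is hard to purify. The fallback sets out from 23 and uses a protected sulfate. 2,2,2-Trichloroethyl chlorosulfate (Cl3CCH2OSO2Cl), DMAP and Et3N in THF give the neutral, chromatographable trichloroethyl sulfate diester F5. HF·pyridine (THF, 0 °C) removes the silylene to give the catechol diester F6. Zn dust and HCO2NH4 (MeOH, rt) cleave the trichloroethyl group reductively and deliver 25, where the route is rejoined.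

**Further compounds**
F1 | step 5 | trimethylsilyl enol ether of 9, {[(5R,6R)-5,6-dimethyl-2-(2-methylbut-3-en-2-yl)-6-{[2,4,5-tris(methoxymethoxy)phenyl]methyl}cyclohex-1-en-1-yl]oxy}trimethylsilane | C[C@@H]1CCC(C(C)(C)C=C)=C(O[Si](C)(C)C)[C@]1(C)Cc1cc(OCOC)c(OCOC)cc1OCOC
F2 | step 5 | (5R,6R)-5,6-dimethyl-2-(2-methylbut-3-en-2-yl)-6-{[2,4,5-tris(methoxymethoxy)phenyl]methyl}cyclohex-2-en-1-one | C[C@@H]1CC=C(C(C)(C)C=C)C(=O)[C@]1(C)Cc1cc(OCOC)c(OCOC)cc1OCOC
F3 | step 5 | 2,3-epoxide of F2 with the epoxide oxygen trans to the C8 methyl | C[C@@H]1C[C@H]2O[C@@]2(C(C)(C)C=C)C(=O)[C@]1(C)Cc1cc(OCOC)c(OCOC)cc1OCOC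
F4 | step 7 | (4R,5R)-4,5-dimethyl-2-(2-methylbut-3-en-2-yl)-4-{[2,4,5-tris(methoxymethoxy)phenyl]methyl}cyclohex-2-en-1-one | C[C@@H]1CC(=O)C(C(C)(C)C=C)=C[C@]1(C)Cc1cc(OCOC)c(OCOC)cc1OCOC
F5 | step 16 | 2,2-di-tert-butyl-4-formyl-6-{[(1R,2R,8aS)-1,2,5,5-tetramethyl-1,2,3,5,6,7,8,8a-octahydronaphthalen-1-yl]methyl}-1,3,2-benzodioxasilol-5-yl 2,2,2-trichloroethyl sulfate | C[C@@H]1CC=C2[C@@H](CCCC2(C)C)[C@]1(C)Cc1cc2O[Si](C(C)(C)C)(C(C)(C)C)Oc2c(C=O)c1OS(=O)(=O)OCC(Cl)(Cl)Cl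
F6 | step 16 | 2-formyl-3,4-dihydroxy-6-{[(1R,2R,8aS)-1,2,5,5-tetramethyl-1,2,3,5,6,7,8,8a-octahydronaphthalen-1-yl]methyl}phenyl 2,2,2-trichloroethyl sulfate | C[C@@H]1CC=C2[C@@H](CCCC2(C)C)[C@]1(C)Cc1cc(O)c(O)c(C=O)c1OS(=O)(=O)OCC(Cl)(Cl)Cl
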